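## Structural features

The target is a flavonol: a benzene ring A fused to a 4-pyranone ring C (a 4H-chromen-4-one), with free hydroxyls on C5 and C7, a 4-hydroxyphenyl ring B on C2 and a hydrogen sulfate ester on the oxygen at C3. All fifteen skeletal carbons are trigonal, so the target has no stereocentre and none stand next to each other; the only stereocentre of the route, C2 in 8, 9 and 11, is racemic and disappears when C2 becomes trigonal in 12. The fragile group is the enol-type O–SO3H ester, which is solvolysed by acid and heat and is best carried as a salt; the free polyphenol is also prone to air oxidation in base. The real difficulty is not the carbon skeleton but the four oxygens of similar acidity at C3, C5, C7 and C4', of which only the one at C3 may be sulfated. A route therefore has to deliver the C3 oxygen in a form that differs from the three phenols until the sulfate is in place. The key step exploits the fact that C3 carries oxygen and that C4 is bonded to C4a, one of the two equivalent ring A carbons ortho to O1 in a 3,5-dioxygenated phenoxy unit: a carbene at C4 next to a newly formed C3 carbonyl can be captured by that carbon and so close ring C. Because ring A is symmetrical about the O1–C8a axis, this closure raises no regiochemical question, and the C3 oxygen emerges as a ketone that cannot be confused with a phenol.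

## Logic of the disconnections

16 from 13. Going backwards, the two benzyl–oxygen bonds at O5 and O7 and the acyl–oxygen bond at O4' are restored and the acid is returned to its salt (through 15 and 14). The sulfate is the most fragile function and the phenols must be masked while it is installed, so deprotection comes last. The gain is that 13 is a chromatographable salt with one kind of reactive site. The demand is that deprotection runs under neutral or basic conditions, with acid only at the very end and cold.

13 from 12. The S–O3 bond is cut. In 12 the 3-hydroxyl is the only free OH, so sulfation needs no selectivity; the question of which oxygen is settled earlier. The demand is an electrophile strong enough for a hindered, hydrogen-bonded enolic hydroxyl under conditions that spare the aryl ester.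

12 from 11. The C4 carbonyl oxygen is removed, taking C4 back to a methylene. This is done because 11 is exactly what the key step delivers, and the 3,4-dione that C4 oxidation gives is the keto tautomer of 12. The gain is that the C4 oxidation level need not be carried through the ring closure. The demand is that the oxidant act at C4 and not at C2, whose hydrogen, flanked by aryl and aryloxy, is probably the more acidic α-hydrogen; an oxidation that is productive only at a methylene is therefore preferred to enolate autoxidation.

11 from 9 and 10. The C4–C4a bond and the C3=O bond are cut; the oxygen returns to 10 and C3 and C4 become the carbons of a terminal alkyne. This removes ring C in one operation and leaves an acyclic aryl propargyl ether. Three points are set differently from the simplest version of this idea: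
- A 1,2-hydride shift from C2 is not a threat, because the C3 carbonyl carbon separates C2 from the carbene carbon. The real competitors are direct hydroarylation of the gold-bound alkyne by ring A, a second oxidation of the carbene, and heterolysis of the C2–O1 bond.
- To suppress that heterolysis, the ring B oxygen of 9 is acylated (pivalate) rather than benzylated. A para-alkoxy group would make C2 a benzylic and propargylic cation precursor with an aryloxide leaving group, both under Mitsunobu activation and under cationic gold. A para-acyloxy group makes the ring about as cation-stabilising as phenyl. The skeletons of 9 and 11 are unchanged.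
- A bulky biarylphosphine gold complex replaces a triphenylphosphine one, to disfavour hydroarylation and over-oxidation.

The ring A carbon that attacks is flanked by O1 and one benzyloxy group and is para to the other. The demand on the forward step is chemoselectivity among these pathways.

9 from 8 and 4. The O1–C2 ether bond is cut, which separates ring A from the C2–C3–C4 unit carrying ring B and makes the synthesis convergent. The demand is substitution at the propargylic carbon by oxygen, not by a ring carbon of the ambident phenoxide and not at the alkyne terminus.

8 from 6 and 7. The C2–C3 bond is cut, giving an aldehyde and an acetylide. The demand is that the acetylide add to the aldehyde and leave the aryl ester alone.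

6 from 5. The acyl–oxygen bond is cut; a simple phenol acylation.

4 from 1, through 3 and 2. The two benzyl–oxygen bonds are cut. Direct dibenzylation of 1 would suffer from C-alkylation, so 1 is first peracetylated to 2 and the acetates are exchanged for benzyl groups one at a time. The demand is to stop the exchange after two of the three groups.

## Other disconnections considered

Alternative 1: The cut is the C4a–C5 bond inside ring A, which unravels that ring into an open-chain trioxo ester, methyl (8E)-9-(4-hydroxyphenyl)-3,5,7-trioxonon-8-enoate A2. In the forward direction Mg(OMe)2 would chelate the poly-β-carbonyl chain and direct the C6 carbanion onto the ester carbon (Claisen condensation); aromatisation would give naringenin chalcone A1.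
- In its favour: all fifteen carbons come from one chain and the phloroglucinol pattern of ring A arises by itself. The closure has no regiochemical ambiguity because the ring is symmetrical, which makes it the equal of the chosen plan on that point. Up to A1 no protecting group is needed, which is better than the chosen plan.
- Against it: A2 must be assembled by polyanion acylation and has several ways to go astray. Aldol closure of C2 onto the C7 carbonyl, lactonisation to a 4-hydroxy-2-pyranone and conjugate addition to the enone all compete with the Claisen mode, and the magnesium template only biases the partition.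
- More seriously, A1 still lacks ring C and the C3 oxygen. Alkaline H2O2 cyclisation of 2'-hydroxychalcones (Algar–Flynn–Oyamada) tends toward aurones when the 6'-position is oxygenated, so a longer path through flavanone and dihydroflavonol stages would be expected. That path ends at kaempferol A3, whose four free hydroxyls must then be told apart before O3 can be sulfated.
- Comparison: structurally, the alternative spends its key step on ring A, the one part that can be bought, and leaves ring C and the O3 problem unsolved; the chosen plan forms ring C and delivers O3 as a ketone in one event. Mechanistically, a partition among four cyclisation modes stands against a single intramolecular carbene capture. In step economy it would be shorter to A1 than the chosen plan is to 11 only if A2 were easy to obtain, and it is longer afterwards.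

Alternative 2: The cut is the C7–C8 bond of ring A. Ring C is present from the start as a fully substituted pyranone, methyl 3-{6-[4-(benzyloxy)phenyl]-5-(methoxymethoxy)-2-methyl-4-oxo-4H-pyran-3-yl}-3-oxopropanoate A5. LiN(iPr)2 would deprotonate the ring methyl group and this vinylogous carbanion would attack the side-chain ester; enolisation then gives 4'-O-benzyl-3-O-(methoxymethyl)kaempferol A4.
- In its favour: O3 is differentiated from the outset as an acetal, which equals the chosen plan on the central issue. Ring C arrives at the final oxidation level, so no later C4 oxidation is needed, which is better than the chosen plan.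
- Against it: A5 is a pyranone with five different substituents, and its preparation would probably cost more steps than the whole front half of the chosen route. The β-keto ester methylene is far more acidic than the ring methyl, so the closure must run through a polyanion in which the ester is part of an enolate and a poor electrophile.
- In A4 the C5 and C7 hydroxyls are free. They would have to be protected (the chelated 5-OH reluctantly) before the acetal is removed with acid and O3 is sulfated, which adds about three steps.
- Comparison: structurally, it again builds the cheapest ring at the highest cost. Mechanistically, a Claisen closure onto a deactivated ester is less secure than the capture of a highly electrophilic carbene by an activated arene. In step economy it is clearly behind, despite the two points noted in its favour.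

Alternative 3: The cut is the C3–C4 bond of ring C. The precursor is an ether-linked dialdehyde, rac-2,4-bis(benzyloxy)-6-{1-[4-(benzyloxy)phenyl]-2-oxoethoxy}benzaldehyde A7. A triazolium-derived N-heterocyclic carbene with base would turn the aromatic formyl group into an acyl anion equivalent that adds to the aliphatic formyl group, closing ring C as trans-5,7,4'-tri-O-benzyldihydrokaempferol A6 (racemic, drawn as 2R,3R). Dehydrogenation would give 5,7,4'-tri-O-benzylkaempferol A8, and sulfation and hydrogenolysis would finish.
- In its favour: the C3 oxygen arrives as a secondary alcohol distinct from the phenol ethers, which equals the chosen plan. C4 arrives as the ketone, so only a two-hydrogen dehydrogenation remains, which is better than the C4 methylene oxidation of the chosen plan. A single class of protecting group allows a one-operation final deprotection, which is also better, since the chosen plan needs an extra ester cleavage. No metal catalyst is needed.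
- Against it: A7 is an α-aryl-α-aryloxy acetaldehyde, highly enolisable and air-sensitive. The carbene should add first to this more reactive aliphatic aldehyde, and α-aryloxy aldehydes are known to expel the aryloxide from that adduct (internal redox to an acyl azolium). That would cleave the ether that holds the substrate together.
- The aldehyde that must act as the donor is the 2,6-dioxygenated, electron-rich aromatic one, the least inclined to add the carbene. A forgiving feature is that the regioisomeric acyloin (3-keto-4-hydroxy) would oxidise to the same flavonol.
- Comparison: structurally the two plans are equal in how they distinguish O3. Mechanistically, the alternative has two competing aldehydes and a built-in fragmentation path, against one alkyne and two equivalent arene positions. In step economy the two are about equal, with the alternative slightly ahead in the endgame and behind in the reliability of its key step.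

Key step: step 6

Assumption: the target is taken as the free hydrogen sulfate as drawn; the sulfate is carried as a triethylammonium or potassium salt and the acid form is generated only in the last operation, cold, and lyophilised at once.

## Route

Step 1
Reactants: 1 phloroglucinol (benzene-1,3,5-triol)
Product: 2 benzene-1,3,5-triyl triacetate (phloroglucinol triacetate)
Conditions: Ac2O, pyridine, 0 °C to rt
Reagents that add atoms: acetic anhydride, CC(=O)OC(C)=O
Why: Exhaustive O-acetylation of a phenol (nucleophilic acyl substitution); the triacetate masks the ambident phloroglucinol nucleus so that step 2 can release one phenoxide at a time.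

Step 2
Reactants: 2 benzene-1,3,5-triyl triacetate
Product: 4 3,5-bis(benzyloxy)phenol, via 3,5-bis(benzyloxy)phenyl acetate 3 (not isolated)
Conditions: BnCl (2.05 equiv), NaH (4.2 equiv), DMF, 0 °C, H2O (2.0 equiv) added slowly; then 2 M NaOH, MeOH, rt; 1 M HCl
Reagents that add atoms: benzyl chloride, ClCc1ccccc1
Why: Hydroxide formed in situ cleaves the aryl acetates one at a time and each phenoxide is trapped at once by benzyl chloride (Williamson etherification), which keeps the free phenoxide concentration low and suppresses C-benzylation. With two equivalents of water the exchange should stop, on statistical grounds, mainly at the dibenzyl stage 3; saponification of the last acetate gives 4, and mono- and tri-benzylated material is removed by chromatography.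

Step 3
Reactants: 5 4-hydroxybenzaldehyde
Product: 6 4-formylphenyl pivalate (4-formylphenyl 2,2-dimethylpropanoate)
Conditions: PivCl, Et3N, DMAP (cat.), CH2Cl2, 0 °C to rt
Reagents that add atoms: pivaloyl chloride, CC(C)(C)C(Cl)=O
Why: Acylation of the phenol (nucleophilic acyl substitution, DMAP catalysis). The pivalate, unlike a benzyl ether, does not stabilise a cation at the future C2, and it is hindered enough to survive steps 4 to 8.

Step 4
Reactants: 6 4-formylphenyl pivalate; 7 ethynylmagnesium bromide
Product: 8 rac-4-(1-hydroxyprop-2-yn-1-yl)phenyl pivalate
Conditions: THF, −78 to −30 °C; sat. aq. NH4Cl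
Reagents that add atoms: none
Why: Grignard 1,2-addition of the acetylide to the aldehyde, which at low temperature is far more electrophilic than the hindered aryl pivalate. The new carbinol centre (the future C2) is formed racemic on purpose, because it becomes trigonal in the target.

Step 5
Reactants: 8 rac-4-(1-hydroxyprop-2-yn-1-yl)phenyl pivalate; 4 3,5-bis(benzyloxy)phenol
Product: 9 rac-4-{1-[3,5-bis(benzyloxy)phenoxy]prop-2-yn-1-yl}phenyl pivalate
Conditions: PPh3, DIAD, THF, 0 °C to rt
Reagents that add atoms: none
Why: Mitsunobu etherification: phenol 4 protonates the betaine and its phenoxide displaces the oxyphosphonium group at the propargylic carbon with inversion, which is irrelevant because 8 is racemic. The pivaloyloxy group keeps the activated alcohol from ionising, so attack by oxygen at the propargylic carbon should prevail over C-alkylation of the phenoxide and over attack at the alkyne terminus.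

Step 6
Reactants: 9 rac-4-{1-[3,5-bis(benzyloxy)phenoxy]prop-2-yn-1-yl}phenyl pivalate; 10 8-methylquinoline N-oxide
Product: 11 rac-4-[5,7-bis(benzyloxy)-3-oxochroman-2-yl]phenyl pivalate
Conditions: (Me4tBuXPhos)AuNTf2 (5 mol %; Me4tBuXPhos = di-tert-butyl(2',4',6'-triisopropyl-3,4,5,6-tetramethylbiphenyl-2-yl)phosphine), 10 (1.5 equiv), ClCH2CH2Cl, 0 °C to rt, Ar, no acid additive
Reagents that add atoms: none
Why: The cationic monovalent gold centre coordinates the terminal alkyne of 9, the oxygen of 10 adds to the internal alkyne carbon (future C3) anti to gold, and N–O heterolysis of the resulting vinylgold species releases 8-methylquinoline and leaves an α-oxo gold carbene at the former terminal carbon (future C4). Ring C, a six-membered ring, is then closed by Friedel–Crafts-type attack of a ring A carbon ortho to O1 on the carbene carbon (an exo closure with respect to the gold–carbon bond), followed by rearomatisation and protodeauration, which gives the C3 ketone and the C4–C4a bond of 11. The closest known reaction type is the gold-catalysed N-oxide oxidation of aryl propargyl ethers to chroman-3-ones. No stereocentre is created; the racemic C2 centre of 9 passes into 11 unchanged and becomes trigonal in step 7. The regiochemistry of the oxidation is secured by the terminal alkyne (oxygen to the internal carbon), and that of the arylation by the symmetry of ring A, whose two positions ortho to O1 are equivalent, each flanked by O1 and one benzyloxy group and para to the other. A 1,2-hydride shift from C2 cannot intervene, because the C3 carbonyl carbon lies between C2 and the carbene carbon; the real competitors are direct 6-endo hydroarylation of the gold-bound alkyne to the 2H-chromene, a second oxidation of the carbene to the keto aldehyde, and ionisation of the C2–O1 bond. The first two are countered by having 10 present in excess from the start, by the bulky biarylphosphine ligand and by fast intramolecular capture on the activated ring; the third by the electron-poor pivaloyloxyphenyl group on C2 and the absence of acid.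

Step 7
Reactants: 11 rac-4-[5,7-bis(benzyloxy)-3-oxochroman-2-yl]phenyl pivalate
Product: 12 4-[5,7-bis(benzyloxy)-3-hydroxy-4-oxo-4H-chromen-2-yl]phenyl pivalate (5,7-di-O-benzyl-4'-O-pivaloylkaempferol)
Conditions: SeO2 (1.3 equiv), 1,4-dioxane–H2O (30:1), 70 °C
Reagents that add atoms: selenium dioxide, O=[Se]=O
Why: Riley oxidation: the enol of 11 is attacked by tetravalent selenium, and only the C4 methylene, which carries a second hydrogen, can go on to the carbonyl, so the acidic C2–H cannot divert the reaction as it could in an enolate autoxidation. The resulting chroman-3,4-dione is the keto tautomer of the flavonol and enolises at once to the aromatic pyranone 12, which removes the C2 stereocentre.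

Step 8
Reactants: 12 4-[5,7-bis(benzyloxy)-3-hydroxy-4-oxo-4H-chromen-2-yl]phenyl pivalate
Product: 13 triethylammonium 5,7-bis(benzyloxy)-4-oxo-2-[4-(pivaloyloxy)phenyl]-4H-chromen-3-yl sulfate
Conditions: SO3·NEt3 (4 equiv), Et3N, DMF, 45 °C
Reagents that add atoms: sulfur trioxide–triethylamine complex, CC[N+](CC)(CC)S(=O)(=O)[O-]
Why: O-Sulfation of a hydroxyl group by a sulfur trioxide–amine complex; the 3-hydroxyl is the only free OH of 12, so no regioselectivity is required. The product is obtained as its triethylammonium salt, which is soluble in organic solvents and can be chromatographed on base-washed silica.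

Step 9
Reactants: 13 triethylammonium 5,7-bis(benzyloxy)-4-oxo-2-[4-(pivaloyloxy)phenyl]-4H-chromen-3-yl sulfate
Product: 16 kaempferol 3-O-sulfate, via triethylammonium 4'-O-pivaloylkaempferol 3-O-sulfate 14 (not isolated), via potassium kaempferol 3-O-sulfate 15 (not isolated)
Conditions: H2 (1 atm), 10% Pd/C, MeOH–THF, rt, filter; K2CO3 (3 equiv), MeOH, Ar, rt; 1 M HCl to pH 1, 0 °C, C18 solid-phase extraction, lyophilise
Reagents that add atoms: none
Why: Hydrogenolysis cleaves the two benzyl ethers without touching the sulfate monoester anion or the pyranone; K2CO3 in methanol then removes the aryl pivalate by transesterification (sulfate monoester anions are inert to base); brief cold acidification converts the potassium salt into the acid form. The order keeps acid away from the sulfate until the last moment.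

## Compound list

1 | phloroglucinol (benzene-1,3,5-triol) | Oc1cc(O)cc(O)c1 | starting material
2 | benzene-1,3,5-triyl triacetate | CC(=O)Oc1cc(OC(C)=O)cc(OC(C)=O)c1 | intermediate
3 | 3,5-bis(benzyloxy)phenyl acetate | CC(=O)Oc1cc(OCc2ccccc2)cc(OCc2ccccc2)c1 | intermediate
4 | 3,5-bis(benzyloxy)phenol | Oc1cc(OCc2ccccc2)cc(OCc2ccccc2)c1 | intermediate
5 | 4-hydroxybenzaldehyde | O=Cc1ccc(O)cc1 | starting material
6 | 4-formylphenyl pivalate | CC(C)(C)C(=O)Oc1ccc(C=O)cc1 | intermediate
7 | ethynylmagnesium bromide | C#C[Mg]Br | starting material
8 | rac-4-(1-hydroxyprop-2-yn-1-yl)phenyl pivalate (racemic) | C#CC(O)c1ccc(OC(=O)C(C)(C)C)cc1 | intermediate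
9 | rac-4-{1-[3,5-bis(benzyloxy)phenoxy]prop-2-yn-1-yl}phenyl pivalate (racemic) | C#CC(Oc1cc(OCc2ccccc2)cc(OCc2ccccc2)c1)c1ccc(OC(=O)C(C)(C)C)cc1 | intermediate
10 | 8-methylquinoline N-oxide | Cc1cccc2ccc[n+]([O-])c12 | starting material
11 | rac-4-[5,7-bis(benzyloxy)-3-oxochroman-2-yl]phenyl pivalate (racemic) | O=C1Cc2c(OCc3ccccc3)cc(OCc3ccccc3)cc2OC1c1ccc(OC(=O)C(C)(C)C)cc1 | intermediate
12 | 4-[5,7-bis(benzyloxy)-3-hydroxy-4-oxo-4H-chromen-2-yl]phenyl pivalate | O=c1c(O)c(-c2ccc(OC(=O)C(C)(C)C)cc2)oc2cc(OCc3ccccc3)cc(OCc3ccccc3)c12 | intermediate
13 | triethylammonium 5,7-bis(benzyloxy)-4-oxo-2-[4-(pivaloyloxy)phenyl]-4H-chromen-3-yl sulfate | CC[NH+](CC)CC.O=c1c(OS(=O)(=O)[O-])c(-c2ccc(OC(=O)C(C)(C)C)cc2)oc2cc(OCc3ccccc3)cc(OCc3ccccc3)c12 | intermediate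
14 | triethylammonium 5,7-dihydroxy-4-oxo-2-[4-(pivaloyloxy)phenyl]-4H-chromen-3-yl sulfate | CC[NH+](CC)CC.O=c1c(OS(=O)(=O)[O-])c(-c2ccc(OC(=O)C(C)(C)C)cc2)oc2cc(O)cc(O)c12 | intermediate
15 | potassium kaempferol 3-O-sulfate | [K+].O=c1c(OS(=O)(=O)[O-])c(-c2ccc(O)cc2)oc2cc(O)cc(O)c12 | intermediate
16 | kaempferol 3-O-sulfate | O=c1c(OS(=O)(=O)O)c(-c2ccc(O)cc2)oc2cc(O)cc(O)c12 | target

## Step count and least certain steps

Total step count: 9. Longest linear sequence: 7 steps (steps 1, 2, 5, 6, 7, 8, 9; the branch through steps 3 and 4 is equally long).

Step 6 (key step). The most likely failures are:
- direct gold-catalysed hydroarylation of the alkyne by the very nucleophilic ring A before the N-oxide has added;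
- over-oxidation of the carbene by a second molecule of 10;
- slowing of the catalyst by the liberated quinoline.

Each would divert material from the carbene-capture pathway. The fallback brings the oxygens to C3 and C4 in a different way and sets out from 9. The hydroarylation is run on purpose with Ph3PAuNTf2 and no oxidant (CH2Cl2, rt) to give rac-4-[5,7-bis(benzyloxy)-2H-chromen-2-yl]phenyl pivalate F1. Its C3=C4 bond is dihydroxylated (OsO4 cat., N-methylmorpholine N-oxide, acetone–H2O), with addition expected anti to the C2 aryl group, to give rac-4-[(2R*,3S*,4S*)-5,7-bis(benzyloxy)-3,4-dihydroxychroman-2-yl]phenyl pivalate F2. Both carbinols are then oxidised with 2-iodoxybenzoic acid in DMSO, which oxidises 1,2-diols without C–C cleavage. The resulting 3,4-dione is the keto tautomer of the flavonol, so the fallback comes back to the route at 12 and bypasses 11.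

Step 7. The most likely failures are electrophilic attack of the selenium reagent on the electron-rich ring A or at C2 instead of C4, incomplete conversion at a temperature the sensitive ketone tolerates, and carry-over of selenium traces that later slow the Pd/C hydrogenolysis. The fallback sets out from 11 and uses a condensation that is possible only at a methylene. Heating with tert-butoxybis(dimethylamino)methane (toluene, 50 °C) should give the enaminone rac-4-{5,7-bis(benzyloxy)-4-[(dimethylamino)methylidene]-3-oxochroman-2-yl}phenyl pivalate F3. Dye-sensitised photo-oxygenation (O2, tetraphenylporphyrin, visible light, CH2Cl2, −78 °C) adds singlet oxygen across the enamine double bond, and the dioxetane fragments to the C4 carbonyl and dimethylformamide. The dione enolises, and the route is rejoined at 12.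

Step 5. The most likely failures are attack of the phenoxide through a ring carbon or at the alkyne terminus (allenyl ether), and slow displacement at the hindered secondary centre with build-up of hydrazide adducts. The fallback sets out from 8 and replaces phosphonium activation by copper catalysis. Methyl chloroformate and pyridine (CH2Cl2, 0 °C) give rac-1-[4-(pivaloyloxy)phenyl]prop-2-yn-1-yl methyl carbonate F4. Monovalent copper (Cu(MeCN)4PF6, a 2,6-bis(oxazolinyl)pyridine ligand, iPr2NEt, 0 °C) converts it through the copper acetylide into a copper allenylidene, to which the phenoxide of 4 adds at the propargylic carbon. This returns to the route at 9.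

Step 8. The most likely failures are incomplete sulfation of the hindered, hydrogen-bonded 3-hydroxyl and loss of the polar salt on purification. The fallback sets out from 12 and installs the sulfate as a neutral, chromatographable diester. 2,2,2-Trichloroethyl chlorosulfate with Et3N and DMAP (THF, 0 °C to rt) should give 4-[5,7-bis(benzyloxy)-4-oxo-3-{[(2,2,2-trichloroethoxy)sulfonyl]oxy}-4H-chromen-2-yl]phenyl pivalate F5. Reductive removal of the trichloroethyl group (Zn, HCO2NH4, MeOH, rt), followed by evaporation from methanolic triethylamine, gives the monoester as its triethylammonium salt and comes back to the route at 13.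

Step 9. The most likely failures are solvolytic loss of the sulfate group once the acid form is generated and concentrated, stalling of the hydrogenolysis through catalyst poisoning, and air oxidation of the polyphenolate during the basic ester cleavage. The fallback sets out from 13 and reverses the order, so that the base-mediated step is done on a benzyl-protected, purifiable intermediate and the last bond-breaking event is neutral. K2CO3 in MeOH (rt) gives potassium 5,7-bis(benzyloxy)-2-(4-hydroxyphenyl)-4-oxo-4H-chromen-3-yl sulfate F6, which is purified by reversed-phase chromatography, removing catalyst poisons as well. Hydrogenolysis (H2, Pd(OH)2/C, MeOH) then comes back to the route at 15, which is acidified cold as in step 9.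

## Further compounds

F1 | step 6 | rac-4-[5,7-bis(benzyloxy)-2H-chromen-2-yl]phenyl pivalate | CC(C)(C)C(=O)Oc1ccc(C2C=Cc3c(OCc4ccccc4)cc(OCc4ccccc4)cc3O2)cc1
F2 | step 6 | rac-4-[(2R*,3S*,4S*)-5,7-bis(benzyloxy)-3,4-dihydroxychroman-2-yl]phenyl pivalate (racemic, 2,3-trans-3,4-cis, drawn as 2R,3S,4S) | O[C@H]1[C@@H](O)c2c(OCc3ccccc3)cc(OCc3ccccc3)cc2O[C@@H]1c1ccc(OC(=O)C(C)(C)C)cc1
F3 | step 7 | rac-4-{5,7-bis(benzyloxy)-4-[(dimethylamino)methylidene]-3-oxochroman-2-yl}phenyl pivalate (double-bond geometry not assigned) | CN(C)C=C1C(=O)C(c2ccc(OC(=O)C(C)(C)C)cc2)Oc2cc(OCc3ccccc3)cc(OCc3ccccc3)c12
F4 | step 5 | rac-1-[4-(pivaloyloxy)phenyl]prop-2-yn-1-yl methyl carbonate | C#CC(OC(=O)OC)c1ccc(OC(=O)C(C)(C)C)cc1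
F5 | step 8 | 4-[5,7-bis(benzyloxy)-4-oxo-3-{[(2,2,2-trichloroethoxy)sulfonyl]oxy}-4H-chromen-2-yl]phenyl pivalate | O=c1c(OS(=O)(=O)OCC(Cl)(Cl)Cl)c(-c2ccc(OC(=O)C(C)(C)C)cc2)oc2cc(OCc3ccccc3)cc(OCc3ccccc3)c12
F6 | step 9 | potassium 5,7-bis(benzyloxy)-2-(4-hydroxyphenyl)-4-oxo-4H-chromen-3-yl sulfate | [K+].O=c1c(OS(=O)(=O)[O-])c(-c2ccc(O)cc2)oc2cc(OCc3ccccc3)cc(OCc3ccccc3)c12
A1 | alternative 1 | naringenin chalcone | O=C(/C=C/c1ccc(O)cc1)c1c(O)cc(O)cc1O
A2 | alternative 1 | methyl (8E)-9-(4-hydroxyphenyl)-3,5,7-trioxonon-8-enoate | COC(=O)CC(=O)CC(=O)CC(=O)/C=C/c1ccc(O)cc1
A3 | alternative 1 | kaempferol | O=c1c(O)c(-c2ccc(O)cc2)oc2cc(O)cc(O)c12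
A4 | alternative 2 | 4'-O-benzyl-3-O-(methoxymethyl)kaempferol | COCOc1c(-c2ccc(OCc3ccccc3)cc2)oc2cc(O)cc(O)c2c1=O
A5 | alternative 2 | methyl 3-{6-[4-(benzyloxy)phenyl]-5-(methoxymethoxy)-2-methyl-4-oxo-4H-pyran-3-yl}-3-oxopropanoate | COC(=O)CC(=O)c1c(C)oc(-c2ccc(OCc3ccccc3)cc2)c(OCOC)c1=O
A6 | alternative 3 | trans-5,7,4'-tri-O-benzyldihydrokaempferol (racemic, drawn as 2R,3R) | O=C1c2c(OCc3ccccc3)cc(OCc3ccccc3)cc2O[C@H](c2ccc(OCc3ccccc3)cc2)[C@H]1O
A7 | alternative 3 | rac-2,4-bis(benzyloxy)-6-{1-[4-(benzyloxy)phenyl]-2-oxoethoxy}benzaldehyde | O=CC(Oc1cc(OCc2ccccc2)cc(OCc2ccccc2)c1C=O)c1ccc(OCc2ccccc2)cc1
A8 | alternative 3 | 5,7,4'-tri-O-benzylkaempferol | O=c1c(O)c(-c2ccc(OCc3ccccc3)cc2)oc2cc(OCc3ccccc3)cc(OCc3ccccc3)c12
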